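The route rests on disconnecting the C6–C7 bond between ring A (cyclohexane C1–C6 carrying the 5,6-diol; carotenoid numbering) and the polyene. The lithium acetylide of a complete C31 polyenyne, already bearing the 5′,8′-epoxide end group, adds to (R)-2-(triethylsilyloxy)-2,6,6-trimethylcyclohexanone. This ketone cannot enolise (C1 and C5 are fully substituted) and its C5 silyloxy stereocentre directs attack to the opposite face, so the last C–C bond, the quaternary C6 carbinol and the cis-diol relationship arise together. NaAlH2(OCH2CH2OCH3)2 in the same flask turns C7≡C8 into the E-alkene. Both end groups descend from one Sharpless epoxide of β-cyclogeraniol; C8′ is relayed through an allene.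

Key step: step 19

Remark: carotenoid numbering is used: ring A = cyclohexane C1–C6 (C1 gem-dimethyl, C5 and C6 carbinol carbons), chain C7–C15 and C15′–C9′, ring B = cyclohexene C1′–C6′ fused to the dihydrofuran O–C5′–C6′=C7′–C8′; the target is read as (5R,6S,5′R,8′R), all-E, with a cis-5,6-diol and the C8′ chain trans to the C5′ methyl. All polyenes are handled under argon in the dark.

Step 1
Reactants: 1 β-cyclocitral (2,6,6-trimethylcyclohex-1-ene-1-carbaldehyde)
Product: 2 β-cyclogeraniol [(2,6,6-trimethylcyclohex-1-en-1-yl)methanol]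
Conditions: NaBH4, MeOH, 0 °C
Reagents that add atoms: none
Why: 1,2-hydride reduction of the hindered enal should give the tetrasubstituted allylic alcohol required for a hydroxyl-directed epoxidation.

Step 2
Reactants: 2 β-cyclogeraniol
Product: 3 [(1R,6R)-2,2,6-trimethyl-7-oxabicyclo[4.1.0]heptan-1-yl]methanol
Conditions: Ti(Oi-Pr)4 (cat.), D-(−)-diethyl tartrate (cat.), t-BuOOH, 4 Å molecular sieves, CH2Cl2, −20 °C
Reagents that add atoms: tert-butyl hydroperoxide CC(C)(C)OO
Why: Sharpless asymmetric epoxidation; with the D-(−)-tartrate the oxygen is delivered to the upper face of the allylic alcohol drawn with CH2OH at the lower right, which makes the methyl-bearing carbon R (the fused neighbour follows) and is the only source of absolute configuration in the route.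

Step 3
Reactants: 3 epoxy alcohol
Product: 4 (1S,6R)-2,2,6-trimethyl-7-oxabicyclo[4.1.0]heptane-1-carbaldehyde
Conditions: (n-Pr)4N[RuO4] (cat.), N-methylmorpholine N-oxide, 4 Å molecular sieves, CH2Cl2, rt
Reagents that add atoms: none
Why: Ley–Griffith oxidation of the primary alcohol is neutral and leaves the epoxide and its two fully substituted stereocentres untouched.

Step 4
Reactants: 4 epoxy aldehyde
Product: 5 (1R,6R)-1-ethynyl-2,2,6-trimethyl-7-oxabicyclo[4.1.0]heptane
Conditions: dimethyl (1-diazo-2-oxopropyl)phosphonate, K2CO3, MeOH, 0 °C to rt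
Reagents that add atoms: dimethyl (1-diazo-2-oxopropyl)phosphonate CC(=O)C(=[N+]=[N-])P(=O)(OC)OC
Why: Ohira–Bestmann (Seyferth–Gilbert) homologation converts the non-epimerisable aldehyde into the terminal alkyne under mild base that does not open the epoxide.

Step 5
Reactants: 6 ethyl acetoacetate
Product: 7 ethyl (2E)-3-{[(trifluoromethyl)sulfonyl]oxy}but-2-enoate
Conditions: (CF3SO2)2O, aq. Me4NOH, hexane, 5 °C
Reagents that add atoms: trifluoromethanesulfonic anhydride O=S(=O)(OS(=O)(=O)C(F)(F)F)C(F)(F)F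
Why: O-triflation of the non-chelated tetramethylammonium enolate, which adopts the extended geometry, should give the E enol triflate (triflate trans to the ester).

Step 6
Reactants: 5 ethynyl epoxide; 7 E enol triflate
Product: 8 ethyl (2E)-3-methyl-5-[(1R,6R)-2,2,6-trimethyl-7-oxabicyclo[4.1.0]heptan-1-yl]pent-2-en-4-ynoate
Conditions: PdCl2(PPh3)2 (cat.), CuI (cat.), Et3N, THF, rt
Reagents that add atoms: none
Why: Sonogashira coupling forms the C8′–C9′ bond with retention of the enol triflate geometry, giving the 9′E enyne while the propargylic epoxide survives the mild amine conditions.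

Step 7
Reactants: 8 epoxy enyne ester
Product: 9 ethyl (2E)-5-[(2R)-2-hydroxy-2,6,6-trimethylcyclohexylidene]-3-methylpenta-2,4-dienoate with the Sa (P) allene axis (H-8′ on the face opposite to the C5′ hydroxyl)
Conditions: Pd2(dba)3·CHCl3 (cat.), n-Bu3P (cat.), HCO2H, Et3N, THF, rt
Reagents that add atoms: none
Why: Palladium-catalysed formate hydrogenolysis of a propargylic epoxide: zerovalent palladium opens the C6′–O bond by anti SN2′ oxidative addition and the formate-derived hydride is then transferred from palladium with retention, so H-8′ ends anti to the C5′ oxygen and the centre chirality is converted into the allene axis.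

Step 8
Reactants: 9 allenic hydroxy ester
Product: 10 (2E)-5-[(2R)-2-hydroxy-2,6,6-trimethylcyclohexylidene]-3-methylpenta-2,4-dien-1-ol (Sa allene)
Conditions: (i-Bu)2AlH, CH2Cl2, −78 °C; aq. KNaC4H4O6
Reagents that add atoms: none
Why: Low-temperature hydride reduction of the conjugated ester gives the allylic alcohol without touching the α-hydroxyallene or the 9′E double bond.

Step 9
Reactants: 10 allenic diol
Product: 11 (2E)-3-[(2R,7aR)-4,4,7a-trimethyl-2,4,5,6,7,7a-hexahydro-1-benzofuran-2-yl]but-2-en-1-ol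
Conditions: AuCl3 (cat.), THF, rt
Reagents that add atoms: none
Why: Gold-catalysed 5-endo cycloisomerisation of an α-hydroxyallene (anti oxyauration, then protodeauration with retention) transfers the axial chirality to C8′, so the chain ends trans to the C5′ methyl (8′R); the E-configured primary alcohol cannot reach the allene.

Step 10
Reactants: 11 furanoid allylic alcohol
Product: 13 {(2E)-3-[(2R,7aR)-4,4,7a-trimethyl-2,4,5,6,7,7a-hexahydro-1-benzofuran-2-yl]but-2-en-1-yl}triphenylphosphonium bromide, via allylic bromide 12 (not isolated)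
Conditions: CBr4, PPh3, CH2Cl2, −20 to 0 °C; then PPh3, 0 °C to rt
Reagents that add atoms: tetrabromomethane BrC(Br)(Br)Br; triphenylphosphine c1ccc(cc1)P(c1ccccc1)c1ccccc1
Why: Appel bromination followed by quaternisation of the primary allylic bromide avoids the acid that would epimerise the doubly allylic C8′ ether.

Step 11
Reactants: 13 furanoid phosphonium bromide; 14 (2E,4E,6E)-2,7-dimethylocta-2,4,6-trienedial (excess)
Product: 15 (2E,4E,6E,8E,10E)-2,7-dimethyl-11-[(2R,7aR)-4,4,7a-trimethyl-2,4,5,6,7,7a-hexahydro-1-benzofuran-2-yl]dodeca-2,4,6,8,10-pentaenal (C25 aldehyde)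
Conditions: NaOMe, CH2Cl2/MeOH, 0 °C to rt; then heptane, 80 °C
Reagents that add atoms: none
Why: Wittig olefination of the allylic ylide with one carbonyl of the symmetrical dialdehyde (used in excess) forms C11′=C12′, and warming should relax the hindered 11′Z isomer to E without acid or iodine.

Step 12
Reactants: 16 (2E)-3-methylpent-2-en-4-yn-1-ol
Product: 18 (2E)-3-methyl-5-(trimethylsilyl)pent-2-en-4-yn-1-ol, via bis-silyl ether 17 (not isolated)
Conditions: n-BuLi (2.2 equiv), THF, −78 °C; Me3SiCl, −78 °C to rt; then 1 M aq. HCl, rt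
Reagents that add atoms: chlorotrimethylsilane C[Si](C)(C)Cl
Why: C,O-disilylation of the dianion followed by selective hydrolysis of the labile O–Si bond masks the alkyne C–H for the later phosphonate carbanion chemistry.

Step 13
Reactants: 18 silylated enynol
Product: 19 [(3E)-5-bromo-3-methylpent-3-en-1-yn-1-yl]trimethylsilane
Conditions: PBr3, pyridine (cat.), Et2O, −10 °C
Reagents that add atoms: phosphorus tribromide BrP(Br)Br
Why: Bromination of the primary allylic alcohol with PBr3 proceeds without allylic transposition or loss of the E geometry.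

Step 14
Reactants: 19 allylic bromide
Product: 20 diethyl [(2E)-3-methyl-5-(trimethylsilyl)pent-2-en-4-yn-1-yl]phosphonate
Conditions: P(OEt)3, neat, 110 °C
Reagents that add atoms: triethyl phosphite CCOP(OCC)OCC
Why: Michaelis–Arbuzov reaction of the primary allylic bromide gives the phosphonate, whose carbanion keeps the 9E geometry better than the corresponding ylide.

Step 15
Reactants: 20 enynyl phosphonate; 15 C25 aldehyde
Product: 22 (3E,5E,7E,9E,11E,13E,15E)-3,7,12-trimethyl-16-[(2R,7aR)-4,4,7a-trimethyl-2,4,5,6,7,7a-hexahydro-1-benzofuran-2-yl]heptadeca-3,5,7,9,11,13,15-heptaen-1-yne (C31 polyenyne), via silylated polyenyne 21 (not isolated)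
Conditions: NaN(SiMe3)2, THF, −78 °C; 15, −78 to 0 °C; then MeOH, K2CO3 (cat.), rt
Reagents that add atoms: none
Why: Horner–Wadsworth–Emmons olefination forms C11=C12 with E selectivity and no equilibration step (which would scramble the 9E enyne), and methanolysis in the same flask removes the alkynyl silyl group.

Step 16
Reactants: 4 epoxy aldehyde (second portion)
Product: 24 (1R)-1,3,3-trimethyl-2-methylidenecyclohexan-1-ol, via epoxy hydrazone 23 (not isolated)
Conditions: N2H4·H2O, AcOH (cat.), MeOH, 0 °C to rt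
Reagents that add atoms: none
Why: Wharton transposition: the epoxy hydrazone opens to a vinyl diazene that loses N2, turning the aldehyde carbon into the exocyclic methylene while the C5–O bond and its R configuration are untouched.

Step 17
Reactants: 24 tertiary allylic alcohol
Product: 25 triethyl{[(1R)-1,3,3-trimethyl-2-methylidenecyclohexyl]oxy}silane
Conditions: Et3SiOTf, 2,6-lutidine, CH2Cl2, −78 to 0 °C
Reagents that add atoms: triethylsilyl trifluoromethanesulfonate CC[Si](CC)(CC)OS(=O)(=O)C(F)(F)F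
Why: Silylation of the tertiary alcohol with the silyl triflate installs a non-chelating, fluoride-labile group that will control the face of the key addition and also tames the volatility.

Step 18
Reactants: 25 silyl ether
Product: 26 (2R)-2,6,6-trimethyl-2-[(triethylsilyl)oxy]cyclohexan-1-one
Conditions: O3, CH2Cl2, −78 °C; then Me2S, −78 °C to rt
Reagents that add atoms: ozone [O-][O+]=O
Why: Ozonolysis with reductive work-up cleaves the 1,1-disubstituted alkene to the ketone, which has no α-hydrogen and therefore cannot epimerise or enolise.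

Step 19
Reactants: 22 C31 polyenyne; 26 silyloxy ketone
Product: 28 (5R,6S,5′R,8′R)-5′,8′-epoxy-5-[(triethylsilyl)oxy]-5,6,5′,8′-tetrahydro-β,β-caroten-6-ol, via alkynyl carbinol 27 (not isolated)
Conditions: 22, LiN(SiMe3)2 (1.0 equiv), THF, −78 °C; 26, −78 to 0 °C; then NaAlH2(OCH2CH2OCH3)2, THF/toluene, 0 °C to rt; aq. KNaC4H4O6
Reagents that add atoms: none
Why: LiN(SiMe3)2 removes only the sp C–H of 22 and the lithium acetylide adds 1,2 to the C6 carbonyl of 26 (alkynylation of a ketone, the closest known reaction type), forming the C6–C7 bond; no ring is closed. Because C1 and C5 are both fully substituted the ketone cannot enolise, so addition is the only channel, and the slim sp nucleophile tolerates the doubly neopentyl carbonyl. The new C6 stereocentre is controlled by the C5 silyloxy centre: in the chair with the C5–OSiEt3 bond axial (which avoids a syn-diaxial methyl/methyl contact with C1) the acetylide attacks axially, anti-periplanar to the C–O bond (polar Felkin–Anh, non-chelation control), the other face being screened by the axial C1 methyl and the silyloxy group, so O6 ends cis to O5. Without isolation, NaAlH2(OCH2CH2OCH3)2 trans-hydroaluminates the propargylic alkoxide 27 (hydride to C7, aluminium on C8 in a five-membered alkoxyaluminate) and protonolysis should give the 7E alkene only, the polyene and the cyclic allylic ether being inert to the hydride. The step needs chemoselective acetylide formation, facial selectivity at C6 and E geometry at C7=C8; these are secured by the acidity gap of the terminal alkyne, by the silyl ether on O5 and by the alkoxide-directed anti hydroalumination.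

Step 20
Reactants: 28 C40 mono-silyl ether
Product: 29 (5R,6S,5′R,8′R)-5′,8′-epoxy-5,6,5′,8′-tetrahydro-β,β-carotene-5,6-diol (CNP0378030.1)
Conditions: (n-Bu)4NF, THF, 0 °C to rt
Reagents that add atoms: none
Why: Fluoride-mediated desilylation frees the tertiary C5 hydroxyl under non-acidic conditions, so the acid-labile C8′ ether and the polyene geometry are preserved.

Compound list
1 | β-cyclocitral (2,6,6-trimethylcyclohex-1-ene-1-carbaldehyde) | CC1=C(C=O)C(C)(C)CCC1 | starting material
2 | β-cyclogeraniol, (2,6,6-trimethylcyclohex-1-en-1-yl)methanol | CC1=C(CO)C(C)(C)CCC1 | intermediate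
3 | [(1R,6R)-2,2,6-trimethyl-7-oxabicyclo[4.1.0]heptan-1-yl]methanol | CC1(C)CCC[C@@]2(C)O[C@@]12CO | intermediate
4 | (1S,6R)-2,2,6-trimethyl-7-oxabicyclo[4.1.0]heptane-1-carbaldehyde | CC1(C)CCC[C@@]2(C)O[C@@]12C=O | intermediate
5 | (1R,6R)-1-ethynyl-2,2,6-trimethyl-7-oxabicyclo[4.1.0]heptane | CC1(C)CCC[C@@]2(C)O[C@@]12C#C | intermediate
6 | ethyl acetoacetate | CCOC(=O)CC(C)=O | starting material
7 | ethyl (2E)-3-{[(trifluoromethyl)sulfonyl]oxy}but-2-enoate | CCOC(=O)/C=C(C)/OS(=O)(=O)C(F)(F)F | intermediate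
8 | ethyl (2E)-3-methyl-5-[(1R,6R)-2,2,6-trimethyl-7-oxabicyclo[4.1.0]heptan-1-yl]pent-2-en-4-ynoate | CC1(C)CCC[C@@]2(C)O[C@@]12C#C/C(C)=C/C(=O)OCC | intermediate
9 | ethyl (2E)-5-[(2R)-2-hydroxy-2,6,6-trimethylcyclohexylidene]-3-methylpenta-2,4-dienoate, Sa (P) allene, allenic H anti to the hydroxyl | CC1(C)CCC[C@@](C)(O)C1=[C@@]=C/C(C)=C/C(=O)OCC | intermediate
10 | (2E)-5-[(2R)-2-hydroxy-2,6,6-trimethylcyclohexylidene]-3-methylpenta-2,4-dien-1-ol, Sa (P) allene | CC1(C)CCC[C@@](C)(O)C1=[C@@]=C/C(C)=C/CO | intermediate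
11 | (2E)-3-[(2R,7aR)-4,4,7a-trimethyl-2,4,5,6,7,7a-hexahydro-1-benzofuran-2-yl]but-2-en-1-ol | C/C(=C\CO)[C@H]1C=C2C(C)(C)CCC[C@@]2(C)O1 | intermediate
12 | (2R,7aR)-2-[(2E)-4-bromobut-2-en-2-yl]-4,4,7a-trimethyl-2,4,5,6,7,7a-hexahydro-1-benzofuran | C/C(=C\CBr)[C@H]1C=C2C(C)(C)CCC[C@@]2(C)O1 | intermediate
13 | {(2E)-3-[(2R,7aR)-4,4,7a-trimethyl-2,4,5,6,7,7a-hexahydro-1-benzofuran-2-yl]but-2-en-1-yl}triphenylphosphonium bromide | C/C(=C\C[P+](c3ccccc3)(c4ccccc4)c5ccccc5)[C@H]1C=C2C(C)(C)CCC[C@@]2(C)O1.[Br-] | intermediate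
14 | (2E,4E,6E)-2,7-dimethylocta-2,4,6-trienedial | O=C/C(C)=C/C=C/C=C(C)/C=O | starting material
15 | (2E,4E,6E,8E,10E)-2,7-dimethyl-11-[(2R,7aR)-4,4,7a-trimethyl-2,4,5,6,7,7a-hexahydro-1-benzofuran-2-yl]dodeca-2,4,6,8,10-pentaenal | O=C/C(C)=C/C=C/C=C(C)/C=C/C=C(\C)[C@H]1C=C2C(C)(C)CCC[C@@]2(C)O1 | intermediate
16 | (2E)-3-methylpent-2-en-4-yn-1-ol | C#C/C(C)=C/CO | starting material
17 | trimethyl{[(2E)-3-methyl-5-(trimethylsilyl)pent-2-en-4-yn-1-yl]oxy}silane | C[Si](C)(C)C#C/C(C)=C/CO[Si](C)(C)C | intermediate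
18 | (2E)-3-methyl-5-(trimethylsilyl)pent-2-en-4-yn-1-ol | C[Si](C)(C)C#C/C(C)=C/CO | intermediate
19 | [(3E)-5-bromo-3-methylpent-3-en-1-yn-1-yl]trimethylsilane | C[Si](C)(C)C#C/C(C)=C/CBr | intermediate
20 | diethyl [(2E)-3-methyl-5-(trimethylsilyl)pent-2-en-4-yn-1-yl]phosphonate | C[Si](C)(C)C#C/C(C)=C/CP(=O)(OCC)OCC | intermediate
21 | trimethylsilyl derivative of 22 at the alkyne terminus (all-E) | C[Si](C)(C)C#C/C(C)=C/C=C/C(C)=C/C=C/C=C(C)/C=C/C=C(\C)[C@H]1C=C2C(C)(C)CCC[C@@]2(C)O1 | intermediate
22 | (3E,5E,7E,9E,11E,13E,15E)-3,7,12-trimethyl-16-[(2R,7aR)-4,4,7a-trimethyl-2,4,5,6,7,7a-hexahydro-1-benzofuran-2-yl]heptadeca-3,5,7,9,11,13,15-heptaen-1-yne | C#C/C(C)=C/C=C/C(C)=C/C=C/C=C(C)/C=C/C=C(\C)[C@H]1C=C2C(C)(C)CCC[C@@]2(C)O1 | intermediate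
23 | hydrazone of aldehyde 4, (1R,6R)-configured epoxide | CC1(C)CCC[C@@]2(C)O[C@@]12C=NN | intermediate
24 | (1R)-1,3,3-trimethyl-2-methylidenecyclohexan-1-ol | C=C1C(C)(C)CCC[C@@]1(C)O | intermediate
25 | triethyl{[(1R)-1,3,3-trimethyl-2-methylidenecyclohexyl]oxy}silane | C=C1C(C)(C)CCC[C@@]1(C)O[Si](CC)(CC)CC | intermediate
26 | (2R)-2,6,6-trimethyl-2-[(triethylsilyl)oxy]cyclohexan-1-one | O=C1C(C)(C)CCC[C@@]1(C)O[Si](CC)(CC)CC | intermediate
27 | 7,8-didehydro analogue of 28 (C7≡C8; C5 R, C6 with the same spatial arrangement as in 28, formally R) | CC[Si](CC)(CC)O[C@]1(C)CCCC(C)(C)[C@@]1(O)C#C/C(C)=C/C=C/C(C)=C/C=C/C=C(C)/C=C/C=C(\C)[C@H]2C=C3C(C)(C)CCC[C@@]3(C)O2 | intermediate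
28 | (5R,6S,5′R,8′R)-5′,8′-epoxy-5-[(triethylsilyl)oxy]-5,6,5′,8′-tetrahydro-β,β-caroten-6-ol | CC[Si](CC)(CC)O[C@]1(C)CCCC(C)(C)[C@@]1(O)/C=C/C(C)=C/C=C/C(C)=C/C=C/C=C(C)/C=C/C=C(\C)[C@H]2C=C3C(C)(C)CCC[C@@]3(C)O2 | intermediate
29 | (5R,6S,5′R,8′R)-5′,8′-epoxy-5,6,5′,8′-tetrahydro-β,β-carotene-5,6-diol | O[C@]1(C)CCCC(C)(C)[C@@]1(O)/C=C/C(C)=C/C=C/C(C)=C/C=C/C=C(C)/C=C/C=C(\C)[C@H]2C=C3C(C)(C)CCC[C@@]3(C)O2 | target

Total step count: 20. Longest linear sequence: 13 steps (steps 1, 2, 3, 4, 6, 7, 8, 9, 10, 11, 15, 19, 20).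

Steps most likely to fail

1. Step 19 (key step). The bulky, sparingly soluble polyenyl acetylide may add too slowly to the doubly neopentyl carbonyl. The facial bias may erode if the ring reacts through the other chair. Silyl migration between the cis oxygens may slow the directed hydroalumination. Fallback, setting out from 16 and 26 and coming back at 29: the same C6–C7 bond is made with a small acetylide. Compound 16 is silylated (t-BuMe2SiCl, imidazole) to tert-butyldimethyl{[(2E)-3-methylpent-2-en-4-yn-1-yl]oxy}silane F1. Its lithium acetylide (n-BuLi, THF, −78 °C) is added to 26 to give the C15 alkynyl carbinol F2, where any minor C6 epimer can be removed by chromatography. NaAlH2(OCH2CH2OCH3)2 reduces F2 to the E,E-dienol F3, and (n-Bu)4NF removes both silyl groups to give the triol F4. CBr4/PPh3 converts the primary allylic alcohol into the bromide F5, and PPh3 gives the phosphonium bromide F6. A Wittig reaction of F6 with the C25 aldehyde 15 (NaOMe, then warming in heptane) forms C11=C12 and gives 29 directly.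

2. Step 7. The allenylpalladium intermediate may equilibrate, or hydride may be delivered to the propargylic terminus; either would blur the axis that is later relayed to C8′. Fallback, setting out from 4 and coming back at 11: a Horner–Wadsworth–Emmons reaction of 4 with triethyl 3-methyl-4-phosphonobut-2-enoate gives the epoxy dienoate F7. A trace of HCl in CHCl3 triggers the classical epoxide-to-furanoid rearrangement to the furanoid ester F8 (8′R) together with its 8′S epimer F9, which are separated by chromatography. Reduction of F8 with (i-Bu)2AlH gives 11; this fallback trades stereocontrol at C8′ for a separation.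

3. Step 16. Azine or pyrazoline formation and over-reduction may compete with the hydrazone fragmentation, and the small tertiary alcohol is easily lost on evaporation. Fallback, setting out from 3 and coming back at 24: Appel iodination of 3 (PPh3, I2, imidazole) gives the epoxy iodide F10, and zinc dust in acetic acid/ethanol effects reductive ring-opening elimination to 24.

Further compounds
F1 | step 19 | tert-butyldimethyl{[(2E)-3-methylpent-2-en-4-yn-1-yl]oxy}silane | C#C/C(C)=C/CO[Si](C)(C)C(C)(C)C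
F2 | step 19 | (1R,2R)-1-[(3E)-5-{[tert-butyl(dimethyl)silyl]oxy}-3-methylpent-3-en-1-yn-1-yl]-2,6,6-trimethyl-2-[(triethylsilyl)oxy]cyclohexan-1-ol | CC[Si](CC)(CC)O[C@]1(C)CCCC(C)(C)[C@@]1(O)C#C/C(C)=C/CO[Si](C)(C)C(C)(C)C
F3 | step 19 | (1S,2R)-1-[(1E,3E)-5-{[tert-butyl(dimethyl)silyl]oxy}-3-methylpenta-1,3-dien-1-yl]-2,6,6-trimethyl-2-[(triethylsilyl)oxy]cyclohexan-1-ol | CC[Si](CC)(CC)O[C@]1(C)CCCC(C)(C)[C@@]1(O)/C=C/C(C)=C/CO[Si](C)(C)C(C)(C)C
F4 | step 19 | (2E,4E)-5-[(1S,2R)-1,2-dihydroxy-2,6,6-trimethylcyclohexyl]-3-methylpenta-2,4-dien-1-ol | O[C@]1(C)CCCC(C)(C)[C@@]1(O)/C=C/C(C)=C/CO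
F5 | step 19 | (1S,2R)-1-[(1E,3E)-5-bromo-3-methylpenta-1,3-dien-1-yl]-2,6,6-trimethylcyclohexane-1,2-diol | O[C@]1(C)CCCC(C)(C)[C@@]1(O)/C=C/C(C)=C/CBr
F6 | step 19 | {(2E,4E)-5-[(1S,2R)-1,2-dihydroxy-2,6,6-trimethylcyclohexyl]-3-methylpenta-2,4-dien-1-yl}triphenylphosphonium bromide | O[C@]1(C)CCCC(C)(C)[C@@]1(O)/C=C/C(C)=C/C[P+](c2ccccc2)(c3ccccc3)c4ccccc4.[Br-]
F7 | step 7 | ethyl (2E,4E)-3-methyl-5-[(1S,6R)-2,2,6-trimethyl-7-oxabicyclo[4.1.0]heptan-1-yl]penta-2,4-dienoate | CC1(C)CCC[C@@]2(C)O[C@@]12/C=C/C(C)=C/C(=O)OCC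
F8 | step 7 | ethyl (2E)-3-[(2R,7aR)-4,4,7a-trimethyl-2,4,5,6,7,7a-hexahydro-1-benzofuran-2-yl]but-2-enoate | C/C(=C\C(=O)OCC)[C@H]1C=C2C(C)(C)CCC[C@@]2(C)O1
F9 | step 7 | ethyl (2E)-3-[(2S,7aR)-4,4,7a-trimethyl-2,4,5,6,7,7a-hexahydro-1-benzofuran-2-yl]but-2-enoate | C/C(=C\C(=O)OCC)[C@@H]1C=C2C(C)(C)CCC[C@@]2(C)O1
F10 | step 16 | (1S,6R)-1-(iodomethyl)-2,2,6-trimethyl-7-oxabicyclo[4.1.0]heptane | CC1(C)CCC[C@@]2(C)O[C@@]12CI
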